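**Retrosynthetic overview**

- Target 10 is traced back to the α′-bromo enone 9 (1,2-reduction sets C9), then to the silyl dienol ether 7 (bromination and C10 epimer equilibration), the enone 5 (allylic oxidation at C9) and the bromo chloride 4 (Markovnikov HBr addition across C3=C4 anti to the C2 chlorine).
- The chlorodiene 3 comes from its exocyclic isomer 2, and 2 from (−)-thujopsene 1 in one chloronium-triggered operation: Cl+ on the alkene CH (future C2), cleavage of the cyclopropane bond C4–C6 and of C1–C7, formation of C1–C6.
- The strategy rests on this feature: spiro C6 lies between C11(CH3)2 and the methyl-bearing C7 of ring A and carries ring B with the C2(Cl)/C3(CH3)(Br) pair. This is the thujopsene skeleton with C1 moved from C7 to C6; thujopsene's cyclopropane quaternary carbon is C6 and its only alkene CH is C2.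
- Ring order: ring A (C6–C11) is carried intact from 1; ring B (C1–C6) is made in step 1 by ring contraction; no ring is formed afterwards.

Key step: step 1

Remark on numbering: chamigrane numbering is used throughout, also for 1: ring B = C1H2, C2, C3 (bears C15), C4, C5, spiro C6; ring A = C6, C7 (bears C14), C8, C9, C10, C11 (bears C12 and C13).

Remark on the chemistry (assumption): Cl+ is taken to reach C2 of 1 on the face that carries the angular methyl C14 and the cyclopropane methylene C5, the exposed face if 1 reacts from the folded cis-fused conformer with C8 axial under the other face; this gives 2S, and attack on the other face would give the C2 epimer.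

**Step 1**
Reactants: 1 (−)-thujopsene, (1aS,4aS,8aS)-2,4a,8,8-tetramethyl-1,1a,4,4a,5,6,7,8-octahydrocyclopropa[d]naphthalene
Product: 2 (2S,6S)-2-chloro-chamigra-3,7(14)-diene, expected together with its endocyclic isomer; the unseparated olefin is carried into step 2
Conditions: NCS (1.05 equiv), polymer-bound 2,6-di-tert-butylpyridine (0.3 equiv), (CF3)2CHOH/CH2Cl2 1:3, −40 → −10 °C, dark; filtration, cold aq. NaHCO3, pentane
Reagents that add atoms: N-chlorosuccinimide, O=C1CCC(=O)N1Cl
Why: Proposed new method: NCS activated by hydrogen bonding to the fluorinated alcohol should transfer Cl+ to the alkene CH (C2) of 1 and leave a tertiary cyclopropylcarbinyl cation at C3; the ring-fusion cyclopropane bond C4–C6 then opens to the C3=C4 alkene and a tertiary C6 cation in a seven-membered ring, the C1 methylene shifts from C7 to C6, and the tertiary C7 cation gives up a proton to the succinimide anion from the exposed C14 methyl (2) or from C8 (the endocyclic isomer, into which step 2 converts all material). The closest known reaction type is the Brønsted-acid rearrangement of thujopsene to widdrol and chamigrene olefins (cyclopropylcarbinyl-to-homoallyl opening followed by a 1,2-alkyl shift), set off here by a chloronium ion and not by a proton. Ring B (C1–C6) is closed by Wagner–Meerwein contraction of the seven-membered cation ring onto C6 and not by a cyclisation, while ring A passes through unchanged. C6 is fixed by the suprafacial migration of C1 across the C7–C6 bond and therefore follows from the C7 configuration of the chiral-pool hydrocarbon, and C2 by the face of Cl+ attack stated in the remark above. The step needs C1 to migrate in preference to C14 or C8 and no cation to be intercepted before the shift: the flexible seven-membered ring can bring the C7–C1 bond into overlap with the empty orbital at C6 and contraction relieves its strain, as in the proton-triggered precedent, and the weakly nucleophilic medium, the imide counter-ion and the insoluble hindered base (which also scavenges stray acid that would start the chlorine-free cascade) should prevent capture. Every cation is tertiary, 1 has no second π bond, and the allylic chlorine deactivates the new ring B alkene toward the C7 cation and toward a second Cl+.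

**Step 2**
Reactants: 2 (2S,6S)-2-chloro-chamigra-3,7(14)-diene
Product: 3 (2S,6S)-2-chloro-chamigra-3,7-diene
Conditions: p-TsOH·H2O (5 mol%), CH2Cl2, 0 °C → rt, stopped at convergence
Reagents that add atoms: none
Why: Acid-catalysed exocyclic-to-endocyclic alkene isomerisation, in which reversible protonation of the methylene regenerates the tertiary C7 cation that sheds H8 to give the more substituted ring alkene, while the ring B alkene is shielded from protonation by the inductive effect of the allylic chlorine and no stereocentre is involved.

**Step 3**
Reactants: 3 (2S,6S)-2-chloro-chamigra-3,7-diene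
Product: 4 (2S,3S,6S)-3-bromo-2-chloro-chamigr-7-ene (Br at C3 trans to Cl at C2)
Conditions: HBr (1.05 equiv, gas titrated into CH2Cl2), BHT (cat.), CH2Cl2, −78 → −40 °C, dark
Reagents that add atoms: hydrogen bromide, Br
Why: Ionic Markovnikov hydrobromination, in which protonation at C4 gives the tertiary C3 cation bridged by the neighbouring chlorine and bromide opens it at C3 anti to chlorine (sets 3S), while the ring A alkene should be spared because a bromide at C7 next to the quaternary spiro carbon is too crowded to persist, its protonation is reversible, and only one equivalent is used cold with radical addition suppressed.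

**Step 4**
Reactants: 4 (2S,3S,6S)-3-bromo-2-chloro-chamigr-7-ene
Product: 5 (2S,3S,6S)-3-bromo-2-chloro-chamigr-7-en-9-one
Conditions: CrO3 (12 equiv), 3,5-dimethylpyrazole (12 equiv), CH2Cl2, −20 °C
Reagents that add atoms: chromium trioxide, O=[Cr](=O)=O
Why: Allylic oxidation with the CrO3–3,5-dimethylpyrazole complex, in which C9 is the only allylic methylene left (C6 is quaternary and the C14 methyl reacts more slowly), so the β-methyl enone should form, with the tertiary bromide and secondary chloride inert to the oxidant at low temperature and no stereocentre changed.

**Step 5**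
Reactants: 5 (2S,3S,6S)-3-bromo-2-chloro-chamigr-7-en-9-one
Product: 7 (2S,3S,6R)-3-bromo-2-chloro-9-(trimethylsilyloxy)chamigra-7,9-diene, via lithium dienolate 6 (not isolated)
Conditions: LiN(iPr)2 (1.1 equiv, commercial solution), THF, −78 °C; then Me3SiCl (1.3 equiv), −78 → 0 °C; pentane, filtration, used crude
Reagents that add atoms: chlorotrimethylsilane, C[Si](C)(C)Cl
Why: Kinetic α′-deprotonation of an enone by a lithium amide at −78 °C (C10–H, the isophorone pattern) gives the cross-conjugated dienolate, which is O-silylated; ketone deprotonation is far faster than E2 loss of HBr or HCl at this temperature and no stereocentre is formed.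

**Step 6**
Reactants: 7 (2S,3S,6R)-3-bromo-2-chloro-9-(trimethylsilyloxy)chamigra-7,9-diene
Product: 8 (2S,3S,6R)-3,10-dibromo-2-chloro-chamigr-7-en-9-one as the mixture of its two C10 epimers
Conditions: NBS (1.05 equiv), NaHCO3, THF, −78 → −40 °C
Reagents that add atoms: N-bromosuccinimide, O=C1CCC(=O)N1Br
Why: Electrophilic α-bromination of a silyl enol ether, in which NBS attacks the nucleophilic terminus C10 of the 2-silyloxy diene and loss of the silyl group returns the enone carbonyl; C10 is formed under only weak remote control from ring B (the arms C1 and C5 at the spiro carbon first differ at C2 and C4), so both epimers are expected and are taken on together.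

**Step 7**
Reactants: 8 (2S,3S,6R)-3,10-dibromo-2-chloro-chamigr-7-en-9-one as the mixture of its two C10 epimers
Product: 9 (2S,3S,6R,10R)-3,10-dibromo-2-chloro-chamigr-7-en-9-one
Conditions: DBU (0.1 equiv), CH2Cl2, 0 °C; SiO2 chromatography; recovered 10S epimer returned to the same conditions
Reagents that add atoms: none
Why: Base-catalysed epimerisation through the bromo dienolate, in which C10–H (α to the carbonyl and geminal to bromine) is the most acidic hydrogen and the quaternary C11 rules out both E2 and SN2 at C10, so reversible deprotonation should bring the two epimers to their equilibrium ratio, from which the 10R isomer is separated and the other recycled, while a catalytic amount of amidine at 0 °C should not dehydrobrominate the tertiary C3 bromide.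

**Step 8**
Reactants: 9 (2S,3S,6R,10R)-3,10-dibromo-2-chloro-chamigr-7-en-9-one
Product: 10 (2S,3S,6R,9S,10R)-3,10-dibromo-2-chloro-chamigr-7-en-9-ol (target; OH at C9 cis to Br at C10)
Conditions: iBu2AlH (1.5 equiv), CH2Cl2, −78 °C; aq. KNaC4H4O6
Reagents that add atoms: none
Why: 1,2-Reduction of the β,β-disubstituted enone by a bulky aluminium hydride, with hydride adding to C9 anti to the pseudo-axial C10 bromine (polar Felkin–Anh control), which places OH cis to Br and sets 9S; the alkyl halides are inert at −78 °C and a cis bromohydrin cannot close to an epoxide.

**Compound list**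

1 | (−)-thujopsene, (1aS,4aS,8aS)-2,4a,8,8-tetramethyl-1,1a,4,4a,5,6,7,8-octahydrocyclopropa[d]naphthalene | CC1=CC[C@@]2(CCCC([C@]23[C@H]1C3)(C)C)C | starting material
2 | (2S,6S)-2-chloro-chamigra-3,7(14)-diene | C=C1CCCC(C)(C)[C@@]12CC=C(C)[C@@H](Cl)C2 | intermediate
3 | (2S,6S)-2-chloro-chamigra-3,7-diene | CC1=CCCC(C)(C)[C@@]12CC=C(C)[C@@H](Cl)C2 | intermediate
4 | (2S,3S,6S)-3-bromo-2-chloro-chamigr-7-ene | CC1=CCCC(C)(C)[C@@]12CC[C@](C)(Br)[C@@H](Cl)C2 | intermediate
5 | (2S,3S,6S)-3-bromo-2-chloro-chamigr-7-en-9-one | CC1=CC(=O)CC(C)(C)[C@@]12CC[C@](C)(Br)[C@@H](Cl)C2 | intermediate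
6 | lithium (2S,3S,6R)-3-bromo-2-chloro-chamigra-7,9-dien-9-olate | CC1=CC([O-])=CC(C)(C)[C@@]12CC[C@](C)(Br)[C@@H](Cl)C2.[Li+] | intermediate
7 | (2S,3S,6R)-3-bromo-2-chloro-9-(trimethylsilyloxy)chamigra-7,9-diene | CC1=CC(O[Si](C)(C)C)=CC(C)(C)[C@@]12CC[C@](C)(Br)[C@@H](Cl)C2 | intermediate
8 | (2S,3S,6R)-3,10-dibromo-2-chloro-chamigr-7-en-9-one, mixture of C10 epimers | CC1=CC(=O)C(Br)C(C)(C)[C@@]12CC[C@](C)(Br)[C@@H](Cl)C2 | intermediate
9 | (2S,3S,6R,10R)-3,10-dibromo-2-chloro-chamigr-7-en-9-one | CC1=CC(=O)[C@H](Br)C(C)(C)[C@@]12CC[C@](C)(Br)[C@@H](Cl)C2 | intermediate
10 | (2S,3S,6R,9S,10R)-3,10-dibromo-2-chloro-chamigr-7-en-9-ol | CC1=C[C@H](O)[C@H](Br)C(C)(C)[C@@]12CC[C@](C)(Br)[C@@H](Cl)C2 | target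

**Step count and risks**

Total step count: 8
Longest linear sequence: 8 steps from 1 (steps 1 to 8)

Steps most likely to fail:

1. Step 1 (proposed new method). Cl+ may be delivered to the other face of C2. The first cation may lose a C15 proton, which gives ene-type allylic chlorination without skeletal change. The seven-membered cation may be captured by solvent or imide. The β-chlorine may slow the shift of C1 enough for the better-aligned C14 methyl, or C8, to migrate instead. Fallback with known reaction types, setting out from 1 and coming back at 3: the proton-triggered form of the same rearrangement (anhydrous p-TsOH in benzene, so that the C6 cation is not trapped as widdrol, exocyclic and endocyclic olefins converging under the acid) gives chlorine-free (6R)-chamigra-3,7-diene F1. Allylic oxidation with SeO2 (cat.) and tBuOOH in CH2Cl2 attacks the ring methylene next to the methyl-bearing alkene carbon and gives chamigra-3,7-dien-2-ol F2 as a C2 mixture; the ring A alkene offers only the crowded C14 methyl at its substituted end, so oxidation there should be slower and its products are removed by chromatography. Dess–Martin periodinane gives (6S)-chamigra-3,7-dien-2-one F3. CBS reduction (BH3·SMe2, the methyl oxazaborolidine enantiomer chosen so that the hydroxyl ends on the ring B face opposite to the one required for chlorine) gives (2R,6S)-chamigra-3,7-dien-2-ol F4 under reagent control. PPh3 and hexachloroacetone then replace the allylic hydroxyl by chloride with inversion and without allylic transposition, giving 3 with C2 fixed independently of the facial bias of 1.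

2. Step 3. The ring A alkene may be protonated competitively, after which the C7 cation can revert by the reverse shift of C1 toward the seven-membered skeleton. Halide exchange or ionisation at the allylic chloride may also occur before addition. Fallback, setting out from 3 and coming back at 4: oxymercuration with Hg(OAc)2 in THF/H2O passes through a mercurinium ion and no free cation, so no skeletal shift is possible, and it is sensitive enough to steric hindrance that it should favour the ring B alkene over the one flanked by the spiro carbon. It gives the Markovnikov organomercurial 4-(acetoxymercurio)-2-chloro-chamigr-7-en-3-ol F5 (mercury anti to chlorine, hydroxyl trans to mercury). Demercuration with NaBH4 gives (2S,3R,6S)-2-chloro-chamigr-7-en-3-ol F6. Me3SiBr in CH2Cl2 at −20 °C then ionises only the tertiary C–O bond, and bromide enters anti to chlorine through the same chlorine-bridged cation to give 4, so the C3 configuration of F6 is immaterial.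

3. Step 6. Facial selectivity at C10 may be poor and the equilibrium of step 7 may not favour the required epimer, so that material is lost in repeated separation; the base of step 7 may also deprotonate the C14 methyl and open a Favorskii-type loss of bromide. Fallback, setting out from 5 and coming back at 9: the lithium dienolate 6, generated as in step 5, is hydroxylated with an enantiopure (camphorsulfonyl)oxaziridine (Davis reagent, antipode chosen for the C10 face opposite to the one required for bromine). This gives (2S,3S,6R,10S)-3-bromo-2-chloro-10-hydroxy-chamigr-7-en-9-one F7 under reagent control. Tf2O and 2,6-lutidine at −78 °C convert it into (2S,3S,6R,10S)-3-bromo-2-chloro-10-(trifluoromethylsulfonyloxy)-chamigr-7-en-9-one F8. LiBr in THF then displaces the carbonyl-activated triflate with inversion to give 9; a triflate is chosen because the carbon lies between a carbonyl and a quaternary centre, the pattern of pantolactone triflate, where halide displacement still proceeds with inversion.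

**Further compounds**

F1 | step 1 | (6R)-chamigra-3,7-diene | CC1=CCCC(C)(C)[C@@]12CC=C(C)CC2
F2 | step 1 | (6S)-chamigra-3,7-dien-2-ol (C2 epimers) | CC1=CCCC(C)(C)[C@@]12CC=C(C)C(O)C2
F3 | step 1 | (6S)-chamigra-3,7-dien-2-one | CC1=CCCC(C)(C)[C@@]12CC=C(C)C(=O)C2
F4 | step 1 | (2R,6S)-chamigra-3,7-dien-2-ol | CC1=CCCC(C)(C)[C@@]12CC=C(C)[C@H](O)C2
F5 | step 3 | 4-(acetoxymercurio)-2-chloro-chamigr-7-en-3-ol (OH cis to Cl, Hg trans to OH) | CC1=CCCC(C)(C)[C@@]12C[C@H]([Hg]OC(C)=O)[C@@](C)(O)[C@@H](Cl)C2
F6 | step 3 | (2S,3R,6S)-2-chloro-chamigr-7-en-3-ol | CC1=CCCC(C)(C)[C@@]12CC[C@@](C)(O)[C@@H](Cl)C2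
F7 | step 6 | (2S,3S,6R,10S)-3-bromo-2-chloro-10-hydroxy-chamigr-7-en-9-one | CC1=CC(=O)[C@@H](O)C(C)(C)[C@@]12CC[C@](C)(Br)[C@@H](Cl)C2
F8 | step 6 | (2S,3S,6R,10S)-3-bromo-2-chloro-10-(trifluoromethylsulfonyloxy)-chamigr-7-en-9-one | CC1=CC(=O)[C@@H](OS(=O)(=O)C(F)(F)F)C(C)(C)[C@@]12CC[C@](C)(Br)[C@@H](Cl)C2
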